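## Retrosynthetic overview

1. Target ⇒ bis-silyl ether ⇒ cut of the sp3–sp3 bond C5′–C6′ (side chain numbered C1′–C6′ from chroman C2 to the carbocycle): an (S)-chromanyl (E)-allylic bromide and a cyclohexylmethyl Grignard reagent, joined under copper catalysis.
2. Carbocycle ⇒ cut of its C1–C2 bond (C1 = CH bearing the chain, C2 = CMe2, C3 = CHOH, C6 = C=CH2) back to acyclic (6R)-6,7-epoxyneryl acetate. One Ti(III) radical 6-endo cyclization closes the ring; the Z olefin (not the usual E one) holds the C1 substituent axial in the chair, which gives the trans C1/C3 pair and the exocyclic C6=CH2 in the same operation.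
3. Chroman ⇒ cuts of O1–C8a (Pd C–O coupling) and C4–C4a (B-alkyl Suzuki coupling) back to (S)-linalool, which supplies the quaternary C2 stereocentre, and a 1-iodo-2-bromoarene. The allylic bromide comes from Riley oxidation of the prenyl terminus.
4. Ring order: pyran ring of the chroman (step 5) and cyclohexane (step 9) on separate branches; union in step 13; fluoride deprotection in step 14.

Key step: step 9

Assumption: (S)-(+)-linalool (coriandrol) is bought as the single enantiomer; its enantiomeric purity is carried unchanged into C2 of the chroman.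

## Route

Step 1
Reactants: 1 4-amino-3-methylphenol
Product: 2 2-methyl-4-[(triisopropylsilyl)oxy]aniline
Conditions: TIPSCl (1.1 equiv), imidazole, DMF, 0 °C → rt
Reagents that add atoms: triisopropylsilyl chloride, CC(C)[Si](Cl)(C(C)C)C(C)C
Why: Imidazole-promoted silylation should take the phenolic oxygen in preference to the weakly nucleophilic aniline nitrogen, and the bulky aryl TIPS ether should last through the later basic, oxidative and organometallic steps until fluoride is applied.

Step 2
Reactants: 2 2-methyl-4-[(triisopropylsilyl)oxy]aniline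
Product: 3 2-iodo-6-methyl-4-[(triisopropylsilyl)oxy]aniline
Conditions: NIS (1.05 equiv), MeCN, 0 °C, dark
Reagents that add atoms: N-iodosuccinimide, O=C1CCC(=O)N1I
Why: Electrophilic aromatic iodination is directed by the amino group, whose para position is blocked by the silyloxy group and one ortho position by methyl, so iodine should enter the one free ortho position (the future C4a).

Step 3
Reactants: 3 2-iodo-6-methyl-4-[(triisopropylsilyl)oxy]aniline
Product: 4 2-bromo-1-iodo-3-methyl-5-[(triisopropylsilyl)oxy]benzene
Conditions: t-BuONO, CuBr2, MeCN, 0 → 60 °C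
Reagents that add atoms: copper(II) bromide, Br[Cu]Br
Why: Sandmeyer bromination under anhydrous alkyl nitrite conditions should replace the amino group (the future C8a) by bromine through the diazonium ion and aryl radical, without touching the silyl ether or the C–I bond.

Step 4
Reactants: 5 (S)-(+)-linalool; 4 2-bromo-1-iodo-3-methyl-5-[(triisopropylsilyl)oxy]benzene
Product: 7 (3S)-1-{2-bromo-3-methyl-5-[(triisopropylsilyl)oxy]phenyl}-3,7-dimethyloct-6-en-3-ol, via B-alkyl-9-BBN adduct 6 (not isolated)
Conditions: 9-BBN (1.5 equiv), THF, 0 °C → rt; then 4, PdCl2(dppf) (5 mol %), AsPh3, 3 M aq. K3PO4, DMF, rt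
Reagents that add atoms: none
Why: 9-BBN should hydroborate only the monosubstituted vinyl group (anti-Markovnikov, trisubstituted olefin untouched), and the B-alkyl Suzuki–Miyaura coupling should take place at the C–I bond and leave the flanked C–Br bond; the carbinol stereocentre is not involved.

Step 5
Reactants: 7 (3S)-1-{2-bromo-3-methyl-5-[(triisopropylsilyl)oxy]phenyl}-3,7-dimethyloct-6-en-3-ol
Product: 8 (2S)-2,8-dimethyl-2-(4-methylpent-3-en-1-yl)-6-[(triisopropylsilyl)oxy]chromane
Conditions: Pd(OAc)2 (3 mol %), 2-(di-tert-butylphosphino)-1,1′-binaphthyl (4 mol %), Cs2CO3, toluene, 80 °C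
Reagents that add atoms: none
Why: Intramolecular Pd-catalysed C–O coupling (Buchwald–Hartwig etherification) of the tertiary alkoxide, which has no hydrogen on the carbinol carbon for β-hydride elimination, should close the pyran ring at O1–C8a; the C–O bond of the stereocentre is not broken, so C2 stays S.

Step 6
Reactants: 8 (2S)-2,8-dimethyl-2-(4-methylpent-3-en-1-yl)-6-[(triisopropylsilyl)oxy]chromane
Product: 9 (2E)-5-{(2S)-2,8-dimethyl-6-[(triisopropylsilyl)oxy]chroman-2-yl}-2-methylpent-2-en-1-ol
Conditions: SeO2 (0.3 equiv), t-BuOOH (3 equiv), salicylic acid (0.1 equiv), CH2Cl2, 0 °C → rt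
Reagents that add atoms: selenium dioxide, O=[Se]=O (transfers the oxygen); tert-butyl hydroperoxide, CC(C)(C)OO (re-forms it)
Why: Riley oxidation (ene reaction, then [2,3]-sigmatropic shift) should attack the methyl group at the more substituted olefin terminus that lies trans to the chain and so give the E allylic alcohol, while the allylic and benzylic CH2 groups react more slowly.

Step 7
Reactants: 9 (2E)-5-{(2S)-2,8-dimethyl-6-[(triisopropylsilyl)oxy]chroman-2-yl}-2-methylpent-2-en-1-ol
Product: 10 (2S)-2-[(3E)-5-bromo-4-methylpent-3-en-1-yl]-2,8-dimethyl-6-[(triisopropylsilyl)oxy]chromane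
Conditions: CBr4, PPh3, CH2Cl2, −20 → 0 °C
Reagents that add atoms: carbon tetrabromide, BrC(Br)(Br)Br
Why: The Appel reaction should convert the primary allylic alcohol into the bromide under neutral conditions with the E geometry kept.

Step 8
Reactants: 11 neryl acetate
Product: 12 (2Z)-5-[(2R)-3,3-dimethyloxiran-2-yl]-3-methylpent-2-en-1-yl acetate [(6R)-6,7-epoxyneryl acetate]
Conditions: D-fructose-derived Shi ketone (0.3 equiv), Oxone, K2CO3, Bu4NHSO4, Na2B4O7/EDTA buffer, MeCN–DMM–H2O, 0 °C
Reagents that add atoms: potassium peroxymonosulfate (Oxone), [K+].[O-]S(=O)(=O)OO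
Why: In the Shi epoxidation the electrophilic chiral dioxirane should choose the electron-rich 6,7-olefin over the acetate-deactivated 2,3-olefin, and the spiro transition state of the D-fructose-derived ketone should set R at C6 (the future C3).

Step 9
Reactants: 12 (2Z)-5-[(2R)-3,3-dimethyloxiran-2-yl]-3-methylpent-2-en-1-yl acetate
Product: 13 [(1R,3R)-3-hydroxy-2,2-dimethyl-6-methylidenecyclohexyl]methyl acetate
Conditions: Cp2TiCl2 (2.2 equiv), Mn dust (8 equiv), THF (degassed, 0.02 M), rt; then 1 M HCl
Reagents that add atoms: none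
Why: Titanocene(III) chloride (Nugent–RajanBabu reagent) opens the epoxide homolytically at the tertiary C–O bond, the β-titanoxy tertiary radical at C2 adds 6-endo-trig to C1 of the trisubstituted olefin, and the new tertiary radical at C6 is trapped by a second Ti(III) and loses a β-hydrogen from its methyl group, which gives the exocyclic C6=CH2 without any acid that could move it into the ring. The closest known reaction type is the titanocene(III)-mediated radical cyclization of 6,7-epoxygeranyl acetate and of higher epoxypolyprenes to 3-hydroxy-2,2-dimethyl-6-methylidenecyclohexanes; only the olefin geometry is changed here. The single ring closed is the cyclohexane, by 6-endo-trig radical closure of the C1–C2 bond through a chair-like (Beckwith–Houk) transition state. C3 is not a new centre, since its C–O bond is never broken and it keeps the R configuration from step 8; C1 is the new centre and is controlled by the olefin geometry, because with the bulky titanoxy group equatorial the Z olefin holds CH2OAc (cis to the ring CH2 on the double bond) axial on the forming chair, so that C1–CH2OAc and C3–O should end up trans (1R,3R), where the E isomer would give the cis pair. The step needs chair over boat closure, which the substrate should secure because the axial CH2OAc meets only axial hydrogens at C3 and C5 and lies anti to one methyl of C2 while the boat pays for eclipsing; it needs exo over endo olefin formation, secured by elimination from the least hindered β-position of the bulky titanocene alkyl; and it needs 6-endo over 5-exo addition, secured by attack at the less substituted olefin carbon to give the tertiary radical. Cyclization must also outrun reduction of the first radical by Ti(III), which is why the reaction is run dilute.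

Step 10
Reactants: 13 [(1R,3R)-3-hydroxy-2,2-dimethyl-6-methylidenecyclohexyl]methyl acetate
Product: 14 [(1R,3R)-2,2-dimethyl-6-methylidene-3-[(triethylsilyl)oxy]cyclohexyl]methyl acetate
Conditions: TESOTf, 2,6-lutidine, CH2Cl2, −78 → 0 °C
Reagents that add atoms: triethylsilyl trifluoromethanesulfonate, CC[Si](CC)(CC)OS(=O)(=O)C(F)(F)F
Why: The silyl triflate should silylate the hindered neopentyl-type secondary alcohol, which removes the O–H before the iodination and the organometallic step.

Step 11
Reactants: 14 [(1R,3R)-2,2-dimethyl-6-methylidene-3-[(triethylsilyl)oxy]cyclohexyl]methyl acetate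
Product: 15 [(1R,3R)-2,2-dimethyl-6-methylidene-3-[(triethylsilyl)oxy]cyclohexyl]methanol
Conditions: K2CO3 (0.2 equiv), MeOH, 0 °C → rt
Reagents that add atoms: none
Why: Base-catalysed transesterification should remove the acetate, while the hindered secondary TES ether is stable to carbonate in methanol.

Step 12
Reactants: 15 [(1R,3R)-2,2-dimethyl-6-methylidene-3-[(triethylsilyl)oxy]cyclohexyl]methanol
Product: 16 triethyl{[(1R,3R)-3-(iodomethyl)-2,2-dimethyl-4-methylidenecyclohexyl]oxy}silane
Conditions: PPh3, imidazole, I2 (premixed), THF, 0 → 50 °C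
Reagents that add atoms: iodine, II
Why: Garegg–Samuelsson iodination (SN2 displacement of the alkoxyphosphonium ion by iodide) should convert the primary alcohol into the iodide, and premixing the phosphine and iodine keeps free iodine away from the exocyclic olefin.

Step 13
Reactants: 16 triethyl{[(1R,3R)-3-(iodomethyl)-2,2-dimethyl-4-methylidenecyclohexyl]oxy}silane; 10 (2S)-2-[(3E)-5-bromo-4-methylpent-3-en-1-yl]-2,8-dimethyl-6-[(triisopropylsilyl)oxy]chromane
Product: 19 (2S)-2-{(3E)-6-[(1R,3R)-2,2-dimethyl-6-methylidene-3-[(triethylsilyl)oxy]cyclohexyl]-4-methylhex-3-en-1-yl}-2,8-dimethyl-6-[(triisopropylsilyl)oxy]chromane, via alkyllithium 17 (not isolated), via alkylmagnesium bromide 18 (not isolated)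
Conditions: t-BuLi (2.1 equiv), Et2O–pentane, −78 °C; MgBr2·OEt2, −78 → 0 °C; then slow addition to 10 and Li2CuCl4 (5 mol %), THF, −20 → 0 °C
Reagents that add atoms: none
Why: Iodine–lithium exchange through an ate complex avoids a free homoallyl radical and its rearrangement, and after transmetallation to magnesium the Kochi-type Li2CuCl4-catalysed Grignard coupling with the primary allylic bromide should go at the α-carbon (SN2) with the E geometry kept, forming the C5′–C6′ bond.

Step 14
Reactants: 19 (2S)-2-{(3E)-6-[(1R,3R)-2,2-dimethyl-6-methylidene-3-[(triethylsilyl)oxy]cyclohexyl]-4-methylhex-3-en-1-yl}-2,8-dimethyl-6-[(triisopropylsilyl)oxy]chromane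
Product: 20 (2S)-2-{(3E)-6-[(1R,3R)-3-hydroxy-2,2-dimethyl-6-methylidenecyclohexyl]-4-methylhex-3-en-1-yl}-2,8-dimethylchroman-6-ol (target)
Conditions: TBAF/AcOH (1:1, 4 equiv), THF (degassed), 0 °C → rt
Reagents that add atoms: none
Why: Buffered fluoride should cleave both Si–O bonds (aryl TIPS and secondary TES) without acid, so the exocyclic methylene, the E olefin and the three stereocentres are left as they are.

## Compound list

1 | 4-amino-3-methylphenol | Cc1cc(O)ccc1N | starting material
2 | 2-methyl-4-[(triisopropylsilyl)oxy]aniline | Cc1cc(O[Si](C(C)C)(C(C)C)C(C)C)ccc1N | intermediate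
3 | 2-iodo-6-methyl-4-[(triisopropylsilyl)oxy]aniline | Cc1cc(O[Si](C(C)C)(C(C)C)C(C)C)cc(I)c1N | intermediate
4 | 2-bromo-1-iodo-3-methyl-5-[(triisopropylsilyl)oxy]benzene | Cc1cc(O[Si](C(C)C)(C(C)C)C(C)C)cc(I)c1Br | intermediate
5 | (S)-(+)-linalool, (3S)-3,7-dimethylocta-1,6-dien-3-ol | CC(C)=CCC[C@](C)(O)C=C | starting material
6 | (3R)-1-(9-borabicyclo[3.3.1]nonan-9-yl)-3,7-dimethyloct-6-en-3-ol (same spatial arrangement as 5; the descriptor changes by priority only) | CC(C)=CCC[C@](C)(O)CCB1C2CCCC1CCC2 | intermediate (not isolated)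
7 | (3S)-1-{2-bromo-3-methyl-5-[(triisopropylsilyl)oxy]phenyl}-3,7-dimethyloct-6-en-3-ol | CC(C)=CCC[C@](C)(O)CCc1cc(O[Si](C(C)C)(C(C)C)C(C)C)cc(C)c1Br | intermediate
8 | (2S)-2,8-dimethyl-2-(4-methylpent-3-en-1-yl)-6-[(triisopropylsilyl)oxy]chromane | CC(C)=CCC[C@@]1(C)CCc2cc(O[Si](C(C)C)(C(C)C)C(C)C)cc(C)c2O1 | intermediate
9 | (2E)-5-{(2S)-2,8-dimethyl-6-[(triisopropylsilyl)oxy]chroman-2-yl}-2-methylpent-2-en-1-ol | OC/C(C)=C/CC[C@@]1(C)CCc2cc(O[Si](C(C)C)(C(C)C)C(C)C)cc(C)c2O1 | intermediate
10 | (2S)-2-[(3E)-5-bromo-4-methylpent-3-en-1-yl]-2,8-dimethyl-6-[(triisopropylsilyl)oxy]chromane | BrC/C(C)=C/CC[C@@]1(C)CCc2cc(O[Si](C(C)C)(C(C)C)C(C)C)cc(C)c2O1 | intermediate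
11 | neryl acetate, (2Z)-3,7-dimethylocta-2,6-dien-1-yl acetate | CC(C)=CCC/C(C)=C\COC(C)=O | starting material
12 | (2Z)-5-[(2R)-3,3-dimethyloxiran-2-yl]-3-methylpent-2-en-1-yl acetate | CC1(C)O[C@@H]1CC/C(C)=C\COC(C)=O | intermediate
13 | [(1R,3R)-3-hydroxy-2,2-dimethyl-6-methylidenecyclohexyl]methyl acetate | C=C1CC[C@@H](O)C(C)(C)[C@@H]1COC(C)=O | intermediate
14 | [(1R,3R)-2,2-dimethyl-6-methylidene-3-[(triethylsilyl)oxy]cyclohexyl]methyl acetate | C=C1CC[C@@H](O[Si](CC)(CC)CC)C(C)(C)[C@@H]1COC(C)=O | intermediate
15 | [(1R,3R)-2,2-dimethyl-6-methylidene-3-[(triethylsilyl)oxy]cyclohexyl]methanol | C=C1CC[C@@H](O[Si](CC)(CC)CC)C(C)(C)[C@@H]1CO | intermediate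
16 | triethyl{[(1R,3R)-3-(iodomethyl)-2,2-dimethyl-4-methylidenecyclohexyl]oxy}silane | C=C1CC[C@@H](O[Si](CC)(CC)CC)C(C)(C)[C@@H]1CI | intermediate
17 | {[(1R,3R)-2,2-dimethyl-6-methylidene-3-[(triethylsilyl)oxy]cyclohexyl]methyl}lithium | C=C1CC[C@@H](O[Si](CC)(CC)CC)C(C)(C)[C@@H]1C[Li] | intermediate (not isolated)
18 | {[(1R,3R)-2,2-dimethyl-6-methylidene-3-[(triethylsilyl)oxy]cyclohexyl]methyl}magnesium bromide | C=C1CC[C@@H](O[Si](CC)(CC)CC)C(C)(C)[C@@H]1C[Mg]Br | intermediate (not isolated)
19 | (2S)-2-{(3E)-6-[(1R,3R)-2,2-dimethyl-6-methylidene-3-[(triethylsilyl)oxy]cyclohexyl]-4-methylhex-3-en-1-yl}-2,8-dimethyl-6-[(triisopropylsilyl)oxy]chromane | C=C1CC[C@@H](O[Si](CC)(CC)CC)C(C)(C)[C@@H]1CC/C(C)=C/CC[C@@]1(C)CCc2cc(O[Si](C(C)C)(C(C)C)C(C)C)cc(C)c2O1 | intermediate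
20 | (2S)-2-{(3E)-6-[(1R,3R)-3-hydroxy-2,2-dimethyl-6-methylidenecyclohexyl]-4-methylhex-3-en-1-yl}-2,8-dimethylchroman-6-ol | C=C1CC[C@@H](O)C(C)(C)[C@@H]1CC/C(C)=C/CC[C@@]1(C)CCc2cc(O)cc(C)c2O1 | target

## Step count and risk

Total step count: 14.
Longest linear sequence: 9 steps (steps 1–7, 13 and 14); the carbocycle branch runs over steps 8–12.

Steps most likely to fail:

Step 9. The Z geometry may not be relayed cleanly: part of the radical may close through a boat-like transition state and give the C1 epimer, or β-hydride elimination may not be exo-selective. The fallback moves to the E series, whose cis outcome is established for epoxygeranyl substrates, and inverts C3 afterwards. It sets out at the stage of 11, which is replaced by its commercial E isomer geranyl acetate F1. Shi epoxidation with the enantiomeric (L-fructose-derived) ketone should give (6S)-6,7-epoxygeranyl acetate F2. The same Ti(III) cyclization, now through the all-equatorial chair, should give the cis hydroxy acetate F3, in which C1 already has the R configuration. Dess–Martin oxidation should give the ketone F4, which has no epimerisable hydrogen at C1. Corey–Bakshi–Shibata reduction with the (S)-oxazaborolidine, in which the quaternary C2 is the large group, should then place the hydroxyl R. The route is rejoined at 13.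

Step 13. The organocopper may attack the γ-carbon of the allylic bromide (SN2′), the bromide may homocouple, or halogen–metal exchange may be incomplete at the hindered neopentyl-type carbon. The fallback is sulfone alkylation followed by reductive desulfonylation, and it sets out from 16. Displacement with sodium benzenesulfinate (DMF, heat) should give the phenyl sulfone F5. Deprotonation with n-BuLi (THF–HMPA, −78 °C) and alkylation with 10 should give the sulfone-bearing coupled product F6 as a mixture of epimers at the sulfone carbon. Reductive desulfonylation with sodium amalgam (Na2HPO4, MeOH–THF, −20 °C) removes that centre, and the route is rejoined at 19.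

Step 5. Oxidative addition into the doubly ortho-substituted C–Br bond may be slow, and hydrodebromination may then compete with C–O bond formation. The fallback reverses the order of the two ring bonds: aryl ether first, C4–C4a last. It sets out from 3. Diazotisation and copper-mediated hydroxylation should give 2-iodo-6-methyl-4-[(triisopropylsilyl)oxy]phenol F7. Pd-catalysed asymmetric allylic etherification (Tsuji–Trost) with geranyl methyl carbonate F8 (from geraniol and methyl chloroformate) should give the tertiary aryl ether F9; the enantiomer of the DACH-phenyl bisphosphine ligand that gives the S ether is used. Hydroboration of the vinyl group with 9-BBN gives the borane F10, and intramolecular B-alkyl Suzuki–Miyaura coupling onto the ortho iodide closes the C4–C4a bond. The route is rejoined at 8.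

## Further compounds

F1 | step 9 | geranyl acetate, (2E)-3,7-dimethylocta-2,6-dien-1-yl acetate | CC(C)=CCC/C(C)=C/COC(C)=O
F2 | step 9 | (2E)-5-[(2S)-3,3-dimethyloxiran-2-yl]-3-methylpent-2-en-1-yl acetate | CC1(C)O[C@H]1CC/C(C)=C/COC(C)=O
F3 | step 9 | [(1R,3S)-3-hydroxy-2,2-dimethyl-6-methylidenecyclohexyl]methyl acetate | C=C1CC[C@H](O)C(C)(C)[C@@H]1COC(C)=O
F4 | step 9 | [(1R)-2,2-dimethyl-6-methylidene-3-oxocyclohexyl]methyl acetate | C=C1CCC(=O)C(C)(C)[C@@H]1COC(C)=O
F5 | step 13 | triethyl{[(1R,3R)-2,2-dimethyl-4-methylidene-3-[(phenylsulfonyl)methyl]cyclohexyl]oxy}silane | C=C1CC[C@@H](O[Si](CC)(CC)CC)C(C)(C)[C@@H]1CS(=O)(=O)c1ccccc1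
F6 | step 13 | (2S)-2-{(3E)-6-[(1R,3R)-2,2-dimethyl-6-methylidene-3-[(triethylsilyl)oxy]cyclohexyl]-4-methyl-6-(phenylsulfonyl)hex-3-en-1-yl}-2,8-dimethyl-6-[(triisopropylsilyl)oxy]chromane (both epimers at C6′) | C=C1CC[C@@H](O[Si](CC)(CC)CC)C(C)(C)[C@@H]1C(C/C(C)=C/CC[C@@]1(C)CCc2cc(O[Si](C(C)C)(C(C)C)C(C)C)cc(C)c2O1)S(=O)(=O)c1ccccc1
F7 | step 5 | 2-iodo-6-methyl-4-[(triisopropylsilyl)oxy]phenol | Cc1cc(O[Si](C(C)C)(C(C)C)C(C)C)cc(I)c1O
F8 | step 5 | geranyl methyl carbonate, (2E)-3,7-dimethylocta-2,6-dien-1-yl methyl carbonate | CC(C)=CCC/C(C)=C/COC(=O)OC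
F9 | step 5 | (3S)-3,7-dimethylocta-1,6-dien-3-yl 2-iodo-6-methyl-4-[(triisopropylsilyl)oxy]phenyl ether | CC(C)=CCC[C@@](C)(C=C)Oc1c(C)cc(O[Si](C(C)C)(C(C)C)C(C)C)cc1I
F10 | step 5 | 9-{(3R)-3-{2-iodo-6-methyl-4-[(triisopropylsilyl)oxy]phenoxy}-3,7-dimethyloct-6-en-1-yl}-9-borabicyclo[3.3.1]nonane | CC(C)=CCC[C@@](C)(CCB1C2CCCC1CCC2)Oc1c(C)cc(O[Si](C(C)C)(C(C)C)C(C)C)cc1I
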